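**Plan**

- Retrosynthesis: the (4Z)-olefin of the diene is traced back to an alkyne and the C(sp)–C(sp2) bond to the methylidene carbon is cut (vinyl bromide 18). Then the bond between thiazole C2 and the CMe2 carbon is cut. Last, thiazole 13 is cut at its Z-olefin and the acid fragment at the carbinol–propargyl bond.
- Enabling feature: C2 of the thiazole ring, the carbon between S1 and N3, carries only hydrogen in 13 and is the electrophilic, radical-accepting position of the N3-protonated ring. The exocyclic CMe2 carbon has two identical methyl groups, so it is not stereogenic and can pass through a planar tertiary radical, which a 3-silyloxy-2,2-dimethyl carboxylic acid gives by loss of CO2.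
- Forward: no ring is built, since the thiazole is bought. Redox-active ester 8 (five steps) and thiazole 13 (two steps) are joined by a decarboxylative Minisci C–H alkylation; the chain is then finished by Sonogashira coupling with 18, desilylation and syn semi-reduction of the enyne.
- Stereochemistry: the single (R)-carbinol is set by a chiral phosphoric acid-catalysed propargylation of aldehyde 2 and lies β to the radical centre, untouched. The (2Z)-olefin comes from a lithium-free Wittig reaction, the (4Z)-olefin from the semi-reduction.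

Key step: step 8

Remark: the carbinol carbon of the target is read from the SMILES as (R), and compounds 1, 3, 9, 11, 15 and 16 are taken as purchasable.

**Route**

Step 1
Reactants: 1 methyl 3-hydroxy-2,2-dimethylpropanoate
Product: 2 methyl 2,2-dimethyl-3-oxopropanoate
Conditions: TEMPO (10 mol %), PhI(OAc)2, CH2Cl2, 25 °C
Reagents that add atoms: none
Why: Oxoammonium-mediated oxidation (TEMPO with PhI(OAc)2) of the primary alcohol stops at the aldehyde, which has no α-hydrogen and cannot enolise.

Step 2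
Reactants: 2 methyl 2,2-dimethyl-3-oxopropanoate, 3 4,4,5,5-tetramethyl-2-(propa-1,2-dien-1-yl)-1,3,2-dioxaborolane (allenylboronic acid pinacol ester)
Product: 5 methyl (3R)-3-hydroxy-2,2-dimethylhex-5-ynoate, via boronate ester 4 (not isolated)
Conditions: (R)-TRIP [(R)-3,3'-bis(2,4,6-triisopropylphenyl)-1,1'-binaphthyl-2,2'-diyl hydrogen phosphate] (10 mol %), 4 Å molecular sieves, toluene, 0 °C; then H2O
Reagents that add atoms: none
Why: Chiral phosphoric acid-catalysed allenylboration runs through a closed six-membered transition state with transposition of the allenyl unit (SE2') to the homopropargylic alcohol, and with (R)-TRIP, which binds the boronate oxygen and the formyl hydrogen, the Re face of the aldehyde should be attacked, which sets the (R)-configuration of the only stereocentre.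

Step 3
Reactants: 5 methyl (3R)-3-hydroxy-2,2-dimethylhex-5-ynoate
Product: 6 methyl (3R)-3-{[tert-butyl(dimethyl)silyl]oxy}-2,2-dimethylhex-5-ynoate
Conditions: TBSOTf, 2,6-lutidine, CH2Cl2, 0 °C
Reagents that add atoms: tert-butyldimethylsilyl trifluoromethanesulfonate (TBSOTf), CC(C)(C)[Si](C)(C)OS(=O)(=O)C(F)(F)F
Why: The silyl triflate with 2,6-lutidine silylates even a hindered neopentylic secondary alcohol (silyl ether formation), and the ether later blocks β-lactone formation in the activated ester and is inert to the radical.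

Step 4
Reactants: 6 methyl (3R)-3-{[tert-butyl(dimethyl)silyl]oxy}-2,2-dimethylhex-5-ynoate
Product: 7 (3R)-3-{[tert-butyl(dimethyl)silyl]oxy}-2,2-dimethylhex-5-ynoic acid
Conditions: LiOH, THF/MeOH/H2O, 50 °C; then 1 M HCl, 0 °C
Reagents that add atoms: lithium hydroxide (LiOH), [Li+].[OH-]
Why: Saponification of the methyl ester is slow at a quaternary α-carbon but clean, since there is no α-hydrogen for epimerisation or elimination and the silyl ether is stable to hydroxide.

Step 5
Reactants: 7 (3R)-3-{[tert-butyl(dimethyl)silyl]oxy}-2,2-dimethylhex-5-ynoic acid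
Product: 8 1,3-dioxo-1,3-dihydro-2H-isoindol-2-yl (3R)-3-{[tert-butyl(dimethyl)silyl]oxy}-2,2-dimethylhex-5-ynoate
Conditions: N-hydroxyphthalimide, DIC, DMAP (cat.), CH2Cl2, 25 °C
Reagents that add atoms: N-hydroxyphthalimide, O=C1c2ccccc2C(=O)N1O
Why: Carbodiimide coupling (Steglich-type esterification) with N-hydroxyphthalimide converts the acid into a redox-active ester whose one-electron reduction is within reach of a photocatalyst.

Step 6
Reactants: 9 ethyl 2-(1,3-thiazol-4-yl)acetate
Product: 10 2-(1,3-thiazol-4-yl)acetaldehyde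
Conditions: iBu2AlH (1.1 equiv), CH2Cl2, −78 °C; then H2O
Reagents that add atoms: none
Why: Partial reduction of an ester with one equivalent of iBu2AlH at −78 °C stops at the aldehyde oxidation level, and the crude aldehyde is used at once because it enolises easily.

Step 7
Reactants: 10 2-(1,3-thiazol-4-yl)acetaldehyde, 11 (but-3-en-1-yl)triphenylphosphonium bromide
Product: 13 4-[(2Z)-hexa-2,5-dien-1-yl]-1,3-thiazole, via phosphorus ylide 12 (not isolated)
Conditions: NaN(SiMe3)2, THF, −78 °C; then 10, −78 → 0 °C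
Reagents that add atoms: none
Why: Wittig olefination with a non-stabilised, lithium-free ylide passes through the kinetically favoured cis-oxaphosphetane and should give the (2Z)-olefin, while the low temperature limits enolisation of the aldehyde.

Step 8
Reactants: 8 1,3-dioxo-1,3-dihydro-2H-isoindol-2-yl (3R)-3-{[tert-butyl(dimethyl)silyl]oxy}-2,2-dimethylhex-5-ynoate, 13 4-[(2Z)-hexa-2,5-dien-1-yl]-1,3-thiazole
Product: 14 2-[(3R)-3-{[tert-butyl(dimethyl)silyl]oxy}-2-methylhex-5-yn-2-yl]-4-[(2Z)-hexa-2,5-dien-1-yl]-1,3-thiazole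
Conditions: 4CzIPN (2 mol %), CF3CO2H (3 equiv), 13 (2 equiv), degassed MeCN, blue LEDs (450 nm), 25 °C, argon
Reagents that add atoms: none
Why: The excited photocatalyst transfers one electron to the acid-activated N-(acyloxy)phthalimide 8, which loses phthalimide anion and CO2 to give the tertiary α,α-dimethyl radical; this nucleophilic radical adds to C2 of the N3-protonated thiazole, and the adduct loses the C2 proton and is oxidised by the photocatalyst radical cation to the rearomatised thiazole, so the cycle is redox-neutral. The closest known reaction type is the decarboxylative Minisci alkylation of azoles and azines with tertiary redox-active esters under photoredox catalysis. No ring is closed and no stereocentre is formed, because the new quaternary carbon carries two identical methyl groups, and the (R)-carbinol carbon, β to the radical centre, keeps all four of its bonds. The step needs C2 over C5 selectivity, which protonation at N3 secures by placing the largest LUMO coefficient on the carbon between N3 and S1, while the C4 side chain shields C5 against a tertiary radical. It also needs chemoselectivity, which polarity matching secures: the nucleophilic radical prefers the thiazolium ion to the alkyne and the unactivated olefins, and ring closure onto the alkyne would be 4-exo or 5-endo. The excess of 13 is there to outrun hydrogen abstraction from its allylic CH2 groups, and the silyl ether cannot migrate to the radical centre.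

Step 9
Reactants: 15 3-bromobut-3-en-1-ol, 16 tert-butyl methyl imidodicarbonate
Product: 17 tert-butyl methyl (3-bromobut-3-en-1-yl)imidodicarbonate
Conditions: PPh3, DIAD, THF, 0 → 25 °C
Reagents that add atoms: none
Why: Mitsunobu alkylation of the acidic N–H of the imidodicarbonate (a Gabriel-type nitrogen nucleophile) by the primary alcohol installs the nitrogen with its methoxycarbonyl group already in place, and the vinyl bromide is inert.

Step 10
Reactants: 17 tert-butyl methyl (3-bromobut-3-en-1-yl)imidodicarbonate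
Product: 18 methyl (3-bromobut-3-en-1-yl)carbamate
Conditions: CF3CO2H, CH2Cl2, 0 → 25 °C
Reagents that add atoms: none
Why: Acidolysis removes the tert-butoxycarbonyl group as 2-methylpropene and CO2 (Boc cleavage), whereas the methyl carbamate and the vinyl bromide are stable to CF3CO2H.

Step 11
Reactants: 14 2-[(3R)-3-{[tert-butyl(dimethyl)silyl]oxy}-2-methylhex-5-yn-2-yl]-4-[(2Z)-hexa-2,5-dien-1-yl]-1,3-thiazole, 18 methyl (3-bromobut-3-en-1-yl)carbamate
Product: 19 methyl [(7R)-7-{[tert-butyl(dimethyl)silyl]oxy}-8-{4-[(2Z)-hexa-2,5-dien-1-yl]-1,3-thiazol-2-yl}-8-methyl-3-methylidenenon-4-yn-1-yl]carbamate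
Conditions: Pd(PPh3)4 (5 mol %), CuI (10 mol %), Et3N, THF, 40 °C
Reagents that add atoms: none
Why: Sonogashira coupling of the terminal alkyne with the 2-bromoalkene forms the C(sp)–C(sp2) bond of the enyne under mild amine conditions that leave the skipped diene, the thiazole and the silyl ether untouched.

Step 12
Reactants: 19 methyl [(7R)-7-{[tert-butyl(dimethyl)silyl]oxy}-8-{4-[(2Z)-hexa-2,5-dien-1-yl]-1,3-thiazol-2-yl}-8-methyl-3-methylidenenon-4-yn-1-yl]carbamate
Product: 20 methyl [(7R)-8-{4-[(2Z)-hexa-2,5-dien-1-yl]-1,3-thiazol-2-yl}-7-hydroxy-8-methyl-3-methylidenenon-4-yn-1-yl]carbamate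
Conditions: Bu4NF, THF, 0 → 40 °C; then H2O
Reagents that add atoms: none
Why: Fluoride cleaves the Si–O bond (fluoride-mediated desilylation) without affecting the carbamate, the enyne or the olefins, and the carbinol configuration is not involved.

Step 13
Reactants: 20 methyl [(7R)-8-{4-[(2Z)-hexa-2,5-dien-1-yl]-1,3-thiazol-2-yl}-7-hydroxy-8-methyl-3-methylidenenon-4-yn-1-yl]carbamate
Product: 21 methyl [(4Z,7R)-8-{4-[(2Z)-hexa-2,5-dien-1-yl]-1,3-thiazol-2-yl}-7-hydroxy-8-methyl-3-methylidenenon-4-en-1-yl]carbamate (mycothiazole)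
Conditions: Zn dust activated with Cu(OAc)2 and AgNO3, MeOH/H2O (1:1), 40 °C
Reagents that add atoms: none
Why: Activated zinc in a protic medium delivers two hydrogens to the same side of a conjugated triple bond (zinc–copper–silver semi-reduction of enynes), which should give the (4Z)-diene while isolated olefins are not reduced and the homopropargylic hydroxyl assists the reduction.

**Compound list**

1 | methyl 3-hydroxy-2,2-dimethylpropanoate | COC(=O)C(C)(C)CO | starting material
2 | methyl 2,2-dimethyl-3-oxopropanoate | COC(=O)C(C)(C)C=O | intermediate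
3 | 4,4,5,5-tetramethyl-2-(propa-1,2-dien-1-yl)-1,3,2-dioxaborolane | C=C=CB1OC(C)(C)C(C)(C)O1 | starting material
4 | methyl (3R)-2,2-dimethyl-3-[(4,4,5,5-tetramethyl-1,3,2-dioxaborolan-2-yl)oxy]hex-5-ynoate | COC(=O)C(C)(C)[C@H](OB1OC(C)(C)C(C)(C)O1)CC#C | intermediate
5 | methyl (3R)-3-hydroxy-2,2-dimethylhex-5-ynoate | COC(=O)C(C)(C)[C@H](O)CC#C | intermediate
6 | methyl (3R)-3-{[tert-butyl(dimethyl)silyl]oxy}-2,2-dimethylhex-5-ynoate | COC(=O)C(C)(C)[C@H](O[Si](C)(C)C(C)(C)C)CC#C | intermediate
7 | (3R)-3-{[tert-butyl(dimethyl)silyl]oxy}-2,2-dimethylhex-5-ynoic acid | OC(=O)C(C)(C)[C@H](O[Si](C)(C)C(C)(C)C)CC#C | intermediate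
8 | 1,3-dioxo-1,3-dihydro-2H-isoindol-2-yl (3R)-3-{[tert-butyl(dimethyl)silyl]oxy}-2,2-dimethylhex-5-ynoate | O=C(ON1C(=O)c2ccccc2C1=O)C(C)(C)[C@H](O[Si](C)(C)C(C)(C)C)CC#C | intermediate
9 | ethyl 2-(1,3-thiazol-4-yl)acetate | CCOC(=O)Cc1cscn1 | starting material
10 | 2-(1,3-thiazol-4-yl)acetaldehyde | O=CCc1cscn1 | intermediate
11 | (but-3-en-1-yl)triphenylphosphonium bromide | C=CCC[P+](c1ccccc1)(c1ccccc1)c1ccccc1.[Br-] | starting material
12 | (but-3-en-1-ylidene)triphenyl-λ5-phosphane | C=CCC=P(c1ccccc1)(c1ccccc1)c1ccccc1 | intermediate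
13 | 4-[(2Z)-hexa-2,5-dien-1-yl]-1,3-thiazole | C=CC/C=C\Cc1cscn1 | intermediate
14 | 2-[(3R)-3-{[tert-butyl(dimethyl)silyl]oxy}-2-methylhex-5-yn-2-yl]-4-[(2Z)-hexa-2,5-dien-1-yl]-1,3-thiazole | C=CC/C=C\Cc1csc(C(C)(C)[C@H](O[Si](C)(C)C(C)(C)C)CC#C)n1 | intermediate
15 | 3-bromobut-3-en-1-ol | C=C(Br)CCO | starting material
16 | tert-butyl methyl imidodicarbonate | COC(=O)NC(=O)OC(C)(C)C | starting material
17 | tert-butyl methyl (3-bromobut-3-en-1-yl)imidodicarbonate | C=C(Br)CCN(C(=O)OC)C(=O)OC(C)(C)C | intermediate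
18 | methyl (3-bromobut-3-en-1-yl)carbamate | C=C(Br)CCNC(=O)OC | intermediate
19 | methyl [(7R)-7-{[tert-butyl(dimethyl)silyl]oxy}-8-{4-[(2Z)-hexa-2,5-dien-1-yl]-1,3-thiazol-2-yl}-8-methyl-3-methylidenenon-4-yn-1-yl]carbamate | C=CC/C=C\Cc1csc(C(C)(C)[C@H](O[Si](C)(C)C(C)(C)C)CC#CC(=C)CCNC(=O)OC)n1 | intermediate
20 | methyl [(7R)-8-{4-[(2Z)-hexa-2,5-dien-1-yl]-1,3-thiazol-2-yl}-7-hydroxy-8-methyl-3-methylidenenon-4-yn-1-yl]carbamate | C=CC/C=C\Cc1csc(C(C)(C)[C@H](O)CC#CC(=C)CCNC(=O)OC)n1 | intermediate
21 | methyl [(4Z,7R)-8-{4-[(2Z)-hexa-2,5-dien-1-yl]-1,3-thiazol-2-yl}-7-hydroxy-8-methyl-3-methylidenenon-4-en-1-yl]carbamate (mycothiazole) | C=CC/C=C\Cc1csc(C(C)(C)[C@H](O)C/C=C\C(=C)CCNC(=O)OC)n1 | target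

**Count and risks**

Total step count: 13. Longest linear sequence: 9 steps (steps 1, 2, 3, 4, 5, 8, 11, 12, 13).

Step 8 (most likely to fail). The hindered tertiary radical may abstract hydrogen from the doubly allylic CH2 and the thiazolyl-allylic CH2 of 13 faster than it adds to C2, so that reduction of the radical and degradation of the skipped diene outrun the coupling. Incomplete protonation of the weakly basic thiazole would slow the addition further. The fallback keeps the radical logic but couples before the labile diene exists. It sets out from 8 and uses 9, a thiazole without weak allylic C–H bonds, as the acceptor under the conditions of step 8, which should give ethyl {2-[(3R)-3-{[tert-butyl(dimethyl)silyl]oxy}-2-methylhex-5-yn-2-yl]-1,3-thiazol-4-yl}acetate F1. Partial reduction with iBu2AlH at −78 °C then gives {2-[(3R)-3-{[tert-butyl(dimethyl)silyl]oxy}-2-methylhex-5-yn-2-yl]-1,3-thiazol-4-yl}acetaldehyde F2, and Wittig olefination with ylide 12 returns to the route at 14.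

Step 2. Addition to the neopentylic, ester-bearing aldehyde may be slow under acid catalysis, and the facial selectivity may erode. The fallback replaces catalyst control by reagent control and builds the alkyne afterwards. It sets out from 2: allylboration with B-allyldiisopinocampheylborane, made from (+)-Ipc2BOMe (the borinate derived from (−)-α-pinene) and allylMgBr in Et2O at −78 °C and followed by NaOH/H2O2, should attack the Re face and give methyl (3R)-3-hydroxy-2,2-dimethylhex-5-enoate F3. Silylation with TBSOTf and 2,6-lutidine gives methyl (3R)-3-{[tert-butyl(dimethyl)silyl]oxy}-2,2-dimethylhex-5-enoate F4. Ozonolysis (O3, CH2Cl2, −78 °C, then PPh3) gives methyl (3R)-3-{[tert-butyl(dimethyl)silyl]oxy}-2,2-dimethyl-5-oxopentanoate F5, and Ohira–Bestmann homologation (dimethyl (1-diazo-2-oxopropyl)phosphonate, K2CO3, MeOH) returns to the route at 6.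

Step 13. The reduction on the zinc surface may stall or run on, and the 2-substituted (Z)-diene may isomerise or polymerise during a long reaction; coordination of the thiazole to the metal may add to this. The fallback gives up the enyne and makes the Z-olefin before the thiazole is attached, at a stage with no other olefin present. It sets out from 6:
- Iodination of the alkyne (N-iodosuccinimide, AgNO3 cat., acetone) gives methyl (3R)-3-{[tert-butyl(dimethyl)silyl]oxy}-6-iodo-2,2-dimethylhex-5-ynoate F6.
- Diimide (2-nitrobenzenesulfonyl hydrazide, Et3N, THF/i-PrOH) reduces it by syn addition to methyl (3R,5Z)-3-{[tert-butyl(dimethyl)silyl]oxy}-6-iodo-2,2-dimethylhex-5-enoate F7.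
- Me3SnOH (1,2-dichloroethane, 80 °C) gives (3R,5Z)-3-{[tert-butyl(dimethyl)silyl]oxy}-6-iodo-2,2-dimethylhex-5-enoic acid F8.
- N-hydroxyphthalimide and DIC give 1,3-dioxo-1,3-dihydro-2H-isoindol-2-yl (3R,5Z)-3-{[tert-butyl(dimethyl)silyl]oxy}-6-iodo-2,2-dimethylhex-5-enoate F9.
- The coupling of step 8 with 13 gives 2-[(3R,5Z)-3-{[tert-butyl(dimethyl)silyl]oxy}-6-iodo-2-methylhex-5-en-2-yl]-4-[(2Z)-hexa-2,5-dien-1-yl]-1,3-thiazole F10.
- Separately, bromide 18 is borylated (B2pin2, PdCl2(PPh3)2, PPh3, KOPh, toluene, 50 °C) to methyl [3-(4,4,5,5-tetramethyl-1,3,2-dioxaborolan-2-yl)but-3-en-1-yl]carbamate F11.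
- Suzuki coupling of F10 with F11 (Pd(PPh3)4, aqueous K3PO4, THF), with retention of both olefin geometries, gives methyl [(4Z,7R)-7-{[tert-butyl(dimethyl)silyl]oxy}-8-{4-[(2Z)-hexa-2,5-dien-1-yl]-1,3-thiazol-2-yl}-8-methyl-3-methylidenenon-4-en-1-yl]carbamate F12.
- Bu4NF in THF returns to the route at 21.

**Further compounds**

F1 | step 8 | ethyl {2-[(3R)-3-{[tert-butyl(dimethyl)silyl]oxy}-2-methylhex-5-yn-2-yl]-1,3-thiazol-4-yl}acetate | CCOC(=O)Cc1csc(C(C)(C)[C@H](O[Si](C)(C)C(C)(C)C)CC#C)n1
F2 | step 8 | {2-[(3R)-3-{[tert-butyl(dimethyl)silyl]oxy}-2-methylhex-5-yn-2-yl]-1,3-thiazol-4-yl}acetaldehyde | O=CCc1csc(C(C)(C)[C@H](O[Si](C)(C)C(C)(C)C)CC#C)n1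
F3 | step 2 | methyl (3R)-3-hydroxy-2,2-dimethylhex-5-enoate | COC(=O)C(C)(C)[C@H](O)CC=C
F4 | step 2 | methyl (3R)-3-{[tert-butyl(dimethyl)silyl]oxy}-2,2-dimethylhex-5-enoate | COC(=O)C(C)(C)[C@H](O[Si](C)(C)C(C)(C)C)CC=C
F5 | step 2 | methyl (3R)-3-{[tert-butyl(dimethyl)silyl]oxy}-2,2-dimethyl-5-oxopentanoate | COC(=O)C(C)(C)[C@H](O[Si](C)(C)C(C)(C)C)CC=O
F6 | step 13 | methyl (3R)-3-{[tert-butyl(dimethyl)silyl]oxy}-6-iodo-2,2-dimethylhex-5-ynoate | COC(=O)C(C)(C)[C@H](O[Si](C)(C)C(C)(C)C)CC#CI
F7 | step 13 | methyl (3R,5Z)-3-{[tert-butyl(dimethyl)silyl]oxy}-6-iodo-2,2-dimethylhex-5-enoate | COC(=O)C(C)(C)[C@H](O[Si](C)(C)C(C)(C)C)C/C=C\I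
F8 | step 13 | (3R,5Z)-3-{[tert-butyl(dimethyl)silyl]oxy}-6-iodo-2,2-dimethylhex-5-enoic acid | OC(=O)C(C)(C)[C@H](O[Si](C)(C)C(C)(C)C)C/C=C\I
F9 | step 13 | 1,3-dioxo-1,3-dihydro-2H-isoindol-2-yl (3R,5Z)-3-{[tert-butyl(dimethyl)silyl]oxy}-6-iodo-2,2-dimethylhex-5-enoate | O=C(ON1C(=O)c2ccccc2C1=O)C(C)(C)[C@H](O[Si](C)(C)C(C)(C)C)C/C=C\I
F10 | step 13 | 2-[(3R,5Z)-3-{[tert-butyl(dimethyl)silyl]oxy}-6-iodo-2-methylhex-5-en-2-yl]-4-[(2Z)-hexa-2,5-dien-1-yl]-1,3-thiazole | C=CC/C=C\Cc1csc(C(C)(C)[C@H](O[Si](C)(C)C(C)(C)C)C/C=C\I)n1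
F11 | step 13 | methyl [3-(4,4,5,5-tetramethyl-1,3,2-dioxaborolan-2-yl)but-3-en-1-yl]carbamate | C=C(CCNC(=O)OC)B1OC(C)(C)C(C)(C)O1
F12 | step 13 | methyl [(4Z,7R)-7-{[tert-butyl(dimethyl)silyl]oxy}-8-{4-[(2Z)-hexa-2,5-dien-1-yl]-1,3-thiazol-2-yl}-8-methyl-3-methylidenenon-4-en-1-yl]carbamate | C=CC/C=C\Cc1csc(C(C)(C)[C@H](O[Si](C)(C)C(C)(C)C)C/C=C\C(=C)CCNC(=O)OC)n1
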